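The numbers in the tables were generated by integration on assumed constants, and the scatter is random.

40.0 % of the substrates charged is the most that the flask's [coupling partner] = 0.0400 M can turn, taking one partner to one product. For the opposite outcome, substrates gone first, the partner would have to deliver 0.100 M of product, 2.50 times its own charge. Since its charge is smaller, the coupling partner is the limiting reagent of this reckoning, and the open question is how much of it reaches product.

| flask | left-handed substrate | right-handed substrate | coupling partner | free catalyst | remark | time |
|---|---|---|---|---|---|---|
| east | 0.050 M | 0.050 M | 0.020 M | 4.3 mM | run made earlier |  |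
| west | 0.050 M | 0.050 M | 0.080 M | 4.3 mM | run made earlier |  |
| flask | 0.050 M | 0.050 M | 0.0400 M | 4.3 mM |  | 40 min |

| run | time / min | left-handed product / % | right-handed product / % |
|---|---|---|---|
| east | 2.00 | 1.9 | 1.2 |
| east | 3.00 | 0.5 | 3.0 |
| east | 5.00 | 1.7 | 3.1 |
| east | 8.00 | 0.7 | 3.6 |
| east | 15.0 | 2.5 | 5.5 |
| east | 25.0 | 2.1 | 8.7 |
| west | 1.50 | 0.4 | 4.4 |
| west | 5.00 | 5.0 | 11.8 |
| west | 8.00 | 5.9 | 15.1 |
| west | 12.0 | 8.6 | 19.2 |
| west | 20.0 | 9.7 | 17.5 |
| west | 25.0 | 11.4 | 20.1 |

(readings scatter by 1 percentage point)

- free catalyst is single-handed; left-handed substrate and right-handed substrate are mirror images of each other, charged as a racemate, each of them at the stated concentration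
- an excess is the difference of the two amounts in percent of their sum
- an excess is below zero if the other one leads

* excess of left-handed product over right-handed product in the product at 4.0 min
* excess of left-handed product over right-handed product in the product at 40 min
* part of the left-handed substrate and right-handed substrate charged together that has reacted at 40 min

The west run's product moves from 27.8 % at 12.0 min to 31.5 % at 25.0 min, although its charge of coupling partner allows 80.0 %. Product per partner charged, read at the last readings, is 54.0 % in the east run and 39.4 % in the west run, each reading carrying 1 percentage point. The flask has twice the east charge of coupling partner and half the west charge, so the reckoning made here takes the mean, 46.7 %, as its partner share: product made per partner charged. That gives 18.7 % as product at the end.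

The forecast gives an excess of −52 % (−68 % to −38 %) at 4.0 min, an excess of −41 % (−52 % to −30 %) at 40 min, and 23 % (18 % to 29 %) reacted at 40 min, a part reacted higher than the product of this reckoning. Its reading of the runs: “Rate rises roughly in proportion to coupling partner at first, then collapses far faster than reagent depletion explains”.

The flask gives an excess of −34.4 % at 4.0 min, an excess of −33.9 % at 40 min, and 18.9 % reacted at 40 min. The part reacted lies inside the forecast's range, while the early excess stands above it.

    free catalyst + right-handed substrate ⇌ catalyst intermediate B (K = 47.0 L mol⁻¹, k = 1.60 L mol⁻¹ s⁻¹)
    coupling partner + catalyst intermediate A → free catalyst + left-handed product (k = 0.760 L mol⁻¹ s⁻¹)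
    free catalyst → spent catalyst (k = 6.90 × 10⁻⁴ s⁻¹)
    coupling partner + catalyst intermediate B → free catalyst + right-handed product (k = 0.310 L mol⁻¹ s⁻¹)
    free catalyst + left-handed substrate ⇌ catalyst intermediate A (K = 8.70 L mol⁻¹, k = 0.600 L mol⁻¹ s⁻¹)
    coupling partner → decomposed reagent (k = 0.00130 s⁻¹)
    left-handed substrate ⇌ right-handed substrate (k = 1.70 × 10⁻⁴ s⁻¹)

At 40.0 min the flask holds 17.2 % as product, a partner share of 43.0 %. At 4.00 min the flask's coupling partner is coupling at 0.0622 min⁻¹, slower than its decomposition at 0.0780 min⁻¹, and 0.56 % of it stands at the end beside 0.0226 M of decomposed reagent. From the east to the west run the share read fell 7.3 points per doubling of the coupling partner, so a neighbour flask with 0.16 M of coupling partner, one doubling beyond the west run, should reach 32.1 %, or 51.3 % as product. At 40.0 min that neighbour flask holds 55.9 % as product, with 56.8 % reacted.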